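## The problem

Compound 32 is a 14-membered carbocycle (C1–C14) in which C11 and C14 are joined by an oxygen. An oxolane (O, C11, C12, C13, C14) is thus embedded in the macrocycle as the one-atom bridge of a 15-oxabicyclo[10.2.1]pentadecane. The long bridge carries a conjugated diene, C4(Me)=C5–C6=C7(iPr), with C3 and C6 trans across the first double bond and C5 and C8 cis across the second.

All four stereocentres lie on or next to the oxolane: C14 (R, fully substituted), C11 (S), the tertiary carbinol C10 (R) and the acetoxy-bearing C1 (S). The two ring bonds that leave the oxolane, C14–C1 and C11–C10, are cis.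

C14 is a methyl carbinol carbon of the kind the chiral pool supplies. C11 lies across the oxolane from it and can be tied to it only by a stereospecific ring closure or by a reagent. C10 is next to the C11 methine and can be relayed from it through a chelate with the ring oxygen. C1 is next to the fully substituted C14, whose methyl group and ring methylene differ too little to direct a reagent, so C1 calls for reagent control.

The diene is sensitive to acid, electrophilic oxidants and hydrogenation. The tertiary C10 alcohol is prone to ionisation, the primary dienylic C8 position to allylic transposition once it carries a leaving group, and the acetate has to arrive last.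

Closing a 14-membered ring with only one rigid element is the main skeletal problem, and it should not be left to a reaction that must also set an alkene geometry.

The enabling feature is C9, a methylene flanked by the C10 carbinol carbon and the allylic C8. With C10 at the ketone level and a sulfonyl group on C9, C9 becomes a soft carbon nucleophile one bond away from a primary allylic electrophile. The C10 methyl group can be added to the ketone after the ring is closed.

## Retrosynthesis

**End game: C1–O(acyl), O–Si and C10–CH3.** The acetate is removed from 32 to give diol 31, and 31 is traced to its C1 silyl ether 30. A silyl group survives the basic and reducing steps before it, and a secondary hydroxyl can be acetylated beside the tertiary one at the very end. Cutting the C10–CH3 bond of 30 gives the macrocyclic ketone 29. This is preferred to carrying the tertiary carbinol through the ring closure, because the C10 carbonyl is what activates C9. The forward reaction must deliver methyl to the C11–H face of the five-membered chelate between carbonyl and oxolane oxygen, which is also the outer face of the ring.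

**C9–S.** Ketone 29 is derived from the α-sulfonyl ketone 28 by reductive removal of the sulfonyl group. The sulfone is a traceless activating group. It makes C9 acidic enough for a carbonate base and fixes deprotonation on the C9 side of the ketone, away from the configured C11.

**C8–C9, the ring-forming cut.** Opening 28 between C8 and C9 gives the seco compound 27, a β-keto sulfone with a primary allylic bromide. A closure at C1–C2 would create the C1 stereocentre during macrocyclisation with no means of control. A closure at C5–C6 by sp2–sp2 coupling would put the diene geometry at risk in the ring-forming event. A closure at C9–C10 would need an acyl anion equivalent. Precursor 27 is open-chain apart from the oxolane and already holds C1, C11, C14 and both alkene geometries. The forward reaction is asked for C-alkylation by direct SN2 displacement in dilute solution without disturbing C11.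

**Functional-group adjustments back to the methyl ketone.** Bromide 27 comes from allylic alcohol 26 and this from silyl ether 25. Sulfone 25 comes from sulfide 24, and 24 from methyl ketone 22 by sulfenylation of its methyl group, which thereby becomes C9. The order follows from compatibility: the thiolate released on sulfenylation would displace an allylic halide, and the sulfide oxidation is safest while both allylic oxygens are silylated. The sulfone is therefore completed first and C8 is activated last.

**Exocyclic C10–C bond, glycol cleavage.** Methyl ketone 22 is the cleavage product of a 2-methyl-1,2-diol, carried in protected form as the isopropylidene acetal 20. The extra carbon earns its place: as a primary allylic alcohol it is the handle for the asymmetric epoxidation that sets C11, and as an acetal it keeps C10 inert while C1 is built.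

**C1–C2 and the C1 configuration.** Silyl ether 20 is derived from carbinol 19, 19 from ketone 18 by reagent-controlled reduction, and 18 from the C1 epimers 17. These arise by joining C2 of side-chain iodide 15 to the aldehyde carbon of 7. C1–C2 is the natural seam, since it divides the molecule into the stereochemically dense oxolane and an achiral diene chain. A direct diastereoselective addition was rejected in favour of the oxidation/reduction pair because methyl and ring methylene on C14 offer no dependable bias. Two steps are traded for a predictable C1.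

**The oxolane, O–C11.** Aldehyde 7 comes from vinyl compound 5 and its parent diol 4 by cleavage of the vinyl group. Cutting the O–C11 bond of 4 with inversion leads to the (2R,3R)-epoxy alcohol 3, whose allylic alcohol 2 is the allylic hydroxylation product of (R)-linalool 1. Compound 1 supplies C14 with its methyl group and oxygen in the correct configuration. The chiral epoxidation catalyst, not the substrate, decides C11, so the cis relation across the oxolane does not rest on a remote 1,4-induction.

**The diene chain: C5–C6, C7–C(iPr) and C4–CH3.** Iodide 15 is made from alcohol 14, which is cut at the C5–C6 single bond into alkenyl iodide 11 and alkenylalane 13, formed from but-3-yn-1-ol 12 by methylalumination (C4–CH3 bond). Iodide 11 is the silyl ether of 10, which comes from propargyl alcohol 8 by anti-carbomagnesiation (C7–isopropyl bond) and iodinolysis. Both alkene geometries are fixed by the syn or anti course of a carbometallation and transferred with retention. For these trisubstituted alkenes this is more reliable than a carbonyl olefination.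

## Roads not taken

**Alternative 1:** The cut removes at once the two C–O bonds of the oxolane (O–C11, O–C14) and the hydroxyl C–O bonds at C10 and C1, and arrives at the open-chain Z,Z-1,5-dienoyl camphorsultam A1. In the forward direction KMnO4 adds to the electron-poor C10=C11 double bond of A1 and the manganese ester so formed captures C14=C1, each alkene reacting suprafacially. This gives the cis-oxolane diol A2 with C10, C11, C14 and C1 set together under control of the auxiliary.
- Merits: four stereocentres, including the C10 methyl carbinol, arise in one step; the cis relation across the oxolane follows from the mechanism; both hydroxyls emerge where the target has oxygen.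
- Weak points: A2 reaches only from C9 to C4. C9 sits at the carboxyl level on the auxiliary and must be reduced and joined to C8. C4 is a masked methyl ketone, from which the E-trisubstituted C4=C5 alkene would have to be made by a weakly selective olefination. The macrocyclisation is left entirely open.
- Comparison: in stereochemical economy this road is clearly better than the chosen one, which needs three separate stereo-defining steps (2, 11 and 20) and an oxidation–reduction detour at C1. Against this, precursor 27 of the chosen plan already holds the complete carbon chain with both diene geometries fixed by stereospecific couplings, and the bond that completes the skeleton is the ring closure itself.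

**Alternative 2:** The cut is made at C12–C13, taken back to an alkyne, and at one C–O bond of the oxolane; the precursor is the acyclic diyne A3. Forward, the molybdenum alkylidyne Mo(≡CC6H4OMe)(OSiPh3)3 metathesises the two methyl-capped alkynes of A3 and closes the 14-membered cycloalkyne A4. The triple bond must then be reduced to C12H2–C13H2 and the C11–O–C14 ether closed across the ring.
- Merits: as a ring-closing reaction, alkyne metathesis is more dependable than a carbanion alkylation at high dilution. It tolerates the diene and creates no alkene geometry. In this respect it is superior to step 18.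
- Weak points: the alkyne must afterwards be saturated beside a conjugated diene, where hydrogenation offers little selectivity. The oxolane must be formed late by etherification between a tertiary and a hindered secondary carbinol carbon, one of which has to be displaced with inversion next to the fully substituted C10. All four stereocentres, including the vicinal C10/C11 diol and the tertiary propargylic C14 ether, must be assembled in the open chain.
- Comparison: the chosen plan has the less certain ring closure, but it has the oxolane in place from step 2, never carries unsaturation at C12–C13, and takes C14 from 1.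

**Alternative 3:** The cut is at C11–C12 and C13–C14, the two C–C bonds of the oxolane, and leads to acetoxypyranone A5 and 1,1-dimethoxyethene A6. Forward, loss of the acetoxy group from A5 gives a 3-oxidopyrylium ion that adds A6 across the two carbons flanking the ring oxygen. This closes the oxolane and a seven-membered carbocycle in the bicyclic ketone A7.
- Merits: the oxolane, with the fully substituted C14 and the cis relation of its two ring bonds, arises in one step from two simple components. This is faster than the four steps from 1 to 7.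
- Weak points: A7 is formed as a racemate unless an asymmetric variant is found, whereas the target is a single enantiomer. C12 arrives as a ketal carbon and must be deoxygenated. The three-carbon enone bridge must be cleaved and shortened by one carbon to release C10 and C1. C1, C10, the whole C2–C9 chain and the macrocyclisation are still to come.
- Comparison: this road is quicker to an oxolane. The chosen plan reaches an enantiopure oxolane aldehyde 7 that already carries C10 in usable form and needs no carbon excision.

Key step: step 18

Remark: locants C1–C14 in the comments are those of the carbocycle of 32 (C1 bears the acetate, C4 the methyl and C7 the isopropyl group of the diene, C10 is the methyl carbinol, C11 and C14 are the oxolane carbons).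

Assumption: (R)-linalool 1 of high enantiomeric purity is taken as the commercial chiral-pool material; any 3S enantiomer would surface after step 2 as a separable diastereomer of 4.

## Route

Step 1
Reactants: 1 (R)-linalool
Product: 2 (2E,6R)-2,6-dimethylocta-2,7-diene-1,6-diol
Conditions: SeO2 (cat.), t-BuOOH, salicylic acid (cat.), CH2Cl2, rt
Reagents that add atoms: tert-butyl hydroperoxide, CC(C)(C)OO
Why: SeO2-catalysed allylic hydroxylation (ene reaction, then 2,3-sigmatropic shift) attacks the E-methyl group of the trisubstituted alkene; the vinyl group and the tertiary alcohol are inert and no stereocentre is formed.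

Step 2
Reactants: 2 (2E,6R)-2,6-dimethylocta-2,7-diene-1,6-diol
Product: 4 (2R)-2-[(2S,5R)-5-ethenyl-5-methyloxolan-2-yl]propane-1,2-diol, via epoxy diol 3 (not isolated)
Conditions: Ti(OiPr)4 (10 mol%), D-(−)-diethyl tartrate (12 mol%), t-BuOOH, 4 Å MS, CH2Cl2, −20 °C; crude, then CSA (cat.), CH2Cl2, 0 °C
Reagents that add atoms: tert-butyl hydroperoxide, CC(C)(C)OO
Why: Sharpless asymmetric epoxidation of the primary allylic alcohol with the D-tartrate gives the (2R,3R)-epoxide under reagent control (the tertiary vinyl carbinol is a poor substrate). Acid then triggers 5-exo opening at the secondary epoxide carbon by the tertiary hydroxyl with inversion, which sets C11 as S, cis to the vinyl-bearing bond at C14. The hydroxymethyl group on the tertiary epoxide carbon disfavours the competing 6-endo path.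

Step 3
Reactants: 4 (2R)-2-[(2S,5R)-5-ethenyl-5-methyloxolan-2-yl]propane-1,2-diol
Product: 5 (4R)-4-[(2S,5R)-5-ethenyl-5-methyloxolan-2-yl]-2,2,4-trimethyl-1,3-dioxolane
Conditions: Me2C(OMe)2, PPTS (cat.), CH2Cl2, rt
Reagents that add atoms: 2,2-dimethoxypropane, COC(C)(C)OC
Why: Acid-catalysed transacetalisation to the five-membered isopropylidene acetal, which masks the future C10 carbonyl through the organolithium, oxidation and reduction steps.

Step 4
Reactants: 5 (4R)-4-[(2S,5R)-5-ethenyl-5-methyloxolan-2-yl]-2,2,4-trimethyl-1,3-dioxolane
Product: 7 (2R,5S)-2-methyl-5-[(4R)-2,2,4-trimethyl-1,3-dioxolan-4-yl]oxolane-2-carbaldehyde, via secondary ozonide 6 (not isolated)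
Conditions: O3, CH2Cl2, −78 °C; then PPh3, −78 °C → rt
Reagents that add atoms: ozone, [O-][O+]=O
Why: Ozonolysis of the only alkene with reductive work-up; the aldehyde has no α-hydrogen, so C14 cannot epimerise.

Step 5
Reactants: 8 propargyl alcohol
Product: 10 (2Z)-3-iodo-2-(propan-2-yl)prop-2-en-1-ol, via oxamagnesole 9 (not isolated)
Conditions: i-PrMgCl (2.5 equiv), CuI (10 mol%), Et2O, −20 °C → rt; then I2, THF, −78 → 0 °C
Reagents that add atoms: isopropylmagnesium chloride, CC(C)[Mg]Cl; iodine, II
Why: Copper-catalysed anti-carbomagnesiation of a propargylic alcohol: the alkoxide directs isopropyl to the internal carbon and magnesium to the terminus in a five-membered chelate. Iodinolysis with retention then places iodine cis to CH2OH, the geometry required at C6=C7.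

Step 6
Reactants: 10 (2Z)-3-iodo-2-(propan-2-yl)prop-2-en-1-ol
Product: 11 tert-butyl{[(2Z)-3-iodo-2-(propan-2-yl)prop-2-en-1-yl]oxy}diphenylsilane
Conditions: TBDPSCl, imidazole, CH2Cl2, 0 °C → rt
Reagents that add atoms: tert-butyl(chloro)diphenylsilane, CC(C)(C)[Si](Cl)(c1ccccc1)c1ccccc1
Why: Standard silylation; the diphenylsilyl ether is chosen because it survives t-BuLi, periodic acid and the peroxide oxidation and can later be removed beside the hindered C1 silyl ether.

Step 7
Reactants: 12 but-3-yn-1-ol; 11 tert-butyl{[(2Z)-3-iodo-2-(propan-2-yl)prop-2-en-1-yl]oxy}diphenylsilane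
Product: 14 (3E,5Z)-6-({[tert-butyl(diphenyl)silyl]oxy}methyl)-3,7-dimethylocta-3,5-dien-1-ol, via alkenylalane 13 (not isolated)
Conditions: Me3Al (3 equiv), Cp2ZrCl2 (25 mol%), CH2Cl2, 0 °C → rt; then 11, Pd(PPh3)4 (5 mol%), ZnCl2 (cat.), THF, rt
Reagents that add atoms: trimethylaluminium, C[Al](C)C
Why: Negishi zirconium-catalysed syn-carboalumination puts methyl on the internal and aluminium on the terminal alkyne carbon (E-alkenylalane). The Negishi cross-coupling with 11 proceeds with retention at both alkenyl carbons, so both diene geometries are fixed here.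

Step 8
Reactants: 14 (3E,5Z)-6-({[tert-butyl(diphenyl)silyl]oxy}methyl)-3,7-dimethylocta-3,5-dien-1-ol
Product: 15 tert-butyl{[(2Z,4E)-7-iodo-5-methyl-2-(propan-2-yl)hepta-2,4-dien-1-yl]oxy}diphenylsilane
Conditions: I2, PPh3, imidazole, CH2Cl2, 0 °C
Reagents that add atoms: iodine, II
Why: Appel-type iodination of the primary homoallylic alcohol under neutral conditions that leave the diene and the silyl ether untouched.

Step 9
Reactants: 15 tert-butyl{[(2Z,4E)-7-iodo-5-methyl-2-(propan-2-yl)hepta-2,4-dien-1-yl]oxy}diphenylsilane; 7 (2R,5S)-2-methyl-5-[(4R)-2,2,4-trimethyl-1,3-dioxolan-4-yl]oxolane-2-carbaldehyde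
Product: 17 (4E,6Z)-7-({[tert-butyl(diphenyl)silyl]oxy}methyl)-4,8-dimethyl-1-[(2R,5S)-2-methyl-5-[(4R)-2,2,4-trimethyl-1,3-dioxolan-4-yl]oxolan-2-yl]nona-4,6-dien-1-ol (both C1 epimers), via alkyllithium 16 (not isolated)
Conditions: t-BuLi (2.1 equiv), Et2O/pentane, −78 °C; then 7, −78 → −40 °C
Reagents that add atoms: none
Why: Iodine–lithium exchange gives the primary alkyllithium, which adds to the non-enolisable aldehyde and forms C1–C2; no selectivity is required at C1 because both epimers converge in step 10.

Step 10
Reactants: 17 C1 carbinol (both epimers)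
Product: 18 (4E,6Z)-7-({[tert-butyl(diphenyl)silyl]oxy}methyl)-4,8-dimethyl-1-[(2R,5S)-2-methyl-5-[(4R)-2,2,4-trimethyl-1,3-dioxolan-4-yl]oxolan-2-yl]nona-4,6-dien-1-one
Conditions: Dess–Martin periodinane, NaHCO3, CH2Cl2, 0 °C → rt
Reagents that add atoms: none
Why: Buffered Dess–Martin oxidation converts both epimers into one ketone without affecting diene, acetal or silyl ether.

Step 11
Reactants: 18 C1 ketone
Product: 19 (1S,4E,6Z)-7-({[tert-butyl(diphenyl)silyl]oxy}methyl)-4,8-dimethyl-1-[(2R,5S)-2-methyl-5-[(4R)-2,2,4-trimethyl-1,3-dioxolan-4-yl]oxolan-2-yl]nona-4,6-dien-1-ol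
Conditions: (R)-2-methyl-CBS-oxazaborolidine (0.5 equiv), catecholborane (2 equiv), toluene, −78 → −40 °C
Reagents that add atoms: none
Why: Corey–Bakshi–Shibata reduction: the ketone binds the (R)-oxazaborolidine with the fully substituted C14 as the large group and the CH2CH2 chain as the small one, so hydride reaches the face that gives the 1S carbinol, the sense established for tert-alkyl ketones. Catecholborane is used because it does not hydroborate the diene at low temperature.

Step 12
Reactants: 19 (1S)-carbinol
Product: 20 C1 tert-butyldimethylsilyl ether of 19, tert-butyl{[(1S,4E,6Z)-7-({[tert-butyl(diphenyl)silyl]oxy}methyl)-4,8-dimethyl-1-[(2R,5S)-2-methyl-5-[(4R)-2,2,4-trimethyl-1,3-dioxolan-4-yl]oxolan-2-yl]nona-4,6-dien-1-yl]oxy}dimethylsilane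
Conditions: TBSOTf, 2,6-lutidine, CH2Cl2, −78 → 0 °C
Reagents that add atoms: tert-butyldimethylsilyl trifluoromethanesulfonate, CC(C)(C)[Si](C)(C)OS(=O)(=O)C(F)(F)F
Why: The silyl triflate silylates the hindered secondary alcohol next to the fully substituted C14, which the silyl chloride would not; the buffered low-temperature conditions leave the acetal intact.

Step 13
Reactants: 20 C1 silyl ether acetal
Product: 22 1-[(2S,5R)-5-[(1S,4E,6Z)-1-{[tert-butyl(dimethyl)silyl]oxy}-7-({[tert-butyl(diphenyl)silyl]oxy}methyl)-4,8-dimethylnona-4,6-dien-1-yl]-5-methyloxolan-2-yl]ethan-1-one, via diol 21 (not isolated)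
Conditions: H5IO6, EtOAc, 0 °C → rt
Reagents that add atoms: none
Why: Periodic acid hydrolyses the terminal isopropylidene acetal and cleaves the liberated 1,2-diol in the same flask (glycol cleavage). This gives the C10 methyl ketone, whose methyl group is the future C9; both silyl ethers and the diene tolerate the reagent.

Step 14
Reactants: 22 C10 methyl ketone
Product: 24 1-[(2S,5R)-5-[(1S,4E,6Z)-1-{[tert-butyl(dimethyl)silyl]oxy}-7-({[tert-butyl(diphenyl)silyl]oxy}methyl)-4,8-dimethylnona-4,6-dien-1-yl]-5-methyloxolan-2-yl]-2-(phenylsulfanyl)ethan-1-one, via lithium enolate 23 (not isolated)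
Conditions: LiN(iPr)2 (2.2 equiv), THF, −78 °C; then PhSSPh, HMPA, −78 → −20 °C
Reagents that add atoms: diphenyl disulfide, c1ccc(SSc2ccccc2)cc1
Why: Kinetic deprotonation occurs at the methyl group and not at the hindered α-alkoxy methine C11, and the enolate is sulfenylated by the disulfide. The second equivalent of base holds the more acidic product as its enolate and suppresses double sulfenylation.

Step 15
Reactants: 24 C9 phenyl sulfide
Product: 25 2-(benzenesulfonyl)-1-[(2S,5R)-5-[(1S,4E,6Z)-1-{[tert-butyl(dimethyl)silyl]oxy}-7-({[tert-butyl(diphenyl)silyl]oxy}methyl)-4,8-dimethylnona-4,6-dien-1-yl]-5-methyloxolan-2-yl]ethan-1-one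
Conditions: (NH4)6Mo7O24·4H2O (10 mol%), 30% H2O2, EtOH, 0 °C → rt
Reagents that add atoms: hydrogen peroxide, OO
Why: The heptamolybdate/H2O2 system oxidises sulfide to sulfone and is known to spare unfunctionalised alkenes; both allylic oxygens are silylated, so no hydroxyl-directed epoxidation can occur.

Step 16
Reactants: 25 β-keto sulfone, C8 silyl ether
Product: 26 2-(benzenesulfonyl)-1-[(2S,5R)-5-[(1S,4E,6Z)-1-{[tert-butyl(dimethyl)silyl]oxy}-7-(hydroxymethyl)-4,8-dimethylnona-4,6-dien-1-yl]-5-methyloxolan-2-yl]ethan-1-one
Conditions: TBAF, AcOH (1:1), THF, 0 °C → rt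
Reagents that add atoms: none
Why: Acetic-acid-buffered fluoride removes the unhindered primary diphenylsilyl ether faster than the secondary silyl ether flanked by the fully substituted C14; the buffer keeps the β-keto sulfone protonated.

Step 17
Reactants: 26 β-keto sulfone, C8 alcohol
Product: 27 2-(benzenesulfonyl)-1-[(2S,5R)-5-[(1S,4E,6Z)-7-(bromomethyl)-1-{[tert-butyl(dimethyl)silyl]oxy}-4,8-dimethylnona-4,6-dien-1-yl]-5-methyloxolan-2-yl]ethan-1-one
Conditions: CBr4, PPh3, CH2Cl2, −20 °C; used at once
Reagents that add atoms: carbon tetrabromide, BrC(Br)(Br)Br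
Why: Appel bromination through an alkoxyphosphonium ion gives the primary bromide by SN2 at C8 at low temperature, without ionising the dienylic system and without a base strong enough to start the alkylation.

Step 18
Reactants: 27 seco β-keto sulfone with C8 allylic bromide
Product: 28 (1S,5E,7E,11S,12R)-3-(benzenesulfonyl)-11-{[tert-butyl(dimethyl)silyl]oxy}-8,12-dimethyl-5-(propan-2-yl)-15-oxabicyclo[10.2.1]pentadeca-5,7-dien-2-one (both epimers at the sulfonyl-bearing carbon, C9 of the carbocycle)
Conditions: Cs2CO3 (3 equiv), MeCN, 40 °C; 27 added by syringe pump (final ca. 1 mM)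
Reagents that add atoms: none
Why: Cs2CO3 removes a proton from C9, which is acidified by both the C10 carbonyl and the sulfonyl group and is the only site the carbonate can deprotonate, so C11 stays configured; the stabilised carbanion displaces bromide from the primary allylic C8 in an intramolecular SN2 reaction that forms C8–C9. The closest known reaction type is the macrocyclising alkylation of sulfonyl-stabilised carbanions, and of malonates under Cs2CO3, with allylic halides to give 14-membered carbocycles. The 14-membered carbocycle closes in the exo-tet mode, the leaving group lying outside the new ring; the oxolane is already present and is not formed here. C9 becomes a stereocentre but stays acidic, is formed as a mixture and is erased in step 19, so no element of control is needed. Ring closure over oligomerisation is secured by slow addition to a dilute suspension of the base and by the cis-oxolane, which turns the two chain ends toward each other. C-alkylation over O-alkylation, and direct substitution over attack at C6 or C4 of the dienyl system, follow from a soft, delocalised carbanion meeting an unhindered primary carbon. Because no allyl cation or π-allyl metal species intervenes, the C4=C5 and C6=C7 geometries set in step 7 are carried through unchanged. A second alkylation at C9 is not expected, since the product carbanion is tertiary and the bromide is consumed within the same molecule.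

Step 19
Reactants: 28 macrocyclic α-sulfonyl ketone
Product: 29 (1S,5E,7E,11S,12R)-11-{[tert-butyl(dimethyl)silyl]oxy}-8,12-dimethyl-5-(propan-2-yl)-15-oxabicyclo[10.2.1]pentadeca-5,7-dien-2-one
Conditions: SmI2 (2.2 equiv), THF/MeOH, −78 °C
Reagents that add atoms: none
Why: Reductive desulfonylation of a β-keto sulfone: electron transfer expels benzenesulfinate and C9 is protonated by methanol, removing the temporary stereocentre. A measured amount of reagent at −78 °C avoids further reduction of the product α-alkoxy ketone.

Step 20
Reactants: 29 macrocyclic C10 ketone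
Product: 30 (1S,2R,5E,7E,11S,12R)-11-{[tert-butyl(dimethyl)silyl]oxy}-2,8,12-trimethyl-5-(propan-2-yl)-15-oxabicyclo[10.2.1]pentadeca-5,7-dien-2-ol
Conditions: MeMgBr (3 equiv), Et2O, −78 °C
Reagents that add atoms: methylmagnesium bromide, C[Mg]Br
Why: Grignard addition under the Cram chelate model: magnesium bridges the C10 carbonyl and the oxolane oxygen, and methyl enters from the face that bears C11–H rather than the C12 methylene, giving 10R. The same face is the outer face of the macrocycle, because the other end of the ring (C14 and C1) lies on the C12 side of the chelate plane.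

Step 21
Reactants: 30 C1 silyl ether, C10 carbinol
Product: 31 (1R,2S,5E,7E,11R,12S)-1,5,11-trimethyl-8-(propan-2-yl)-15-oxabicyclo[10.2.1]pentadeca-5,7-diene-2,11-diol
Conditions: TBAF, THF, rt → 45 °C
Reagents that add atoms: none
Why: Fluoride desilylation; the hindered ether needs gentle warming and nothing else in the molecule is fluoride- or base-labile.

Step 22
Reactants: 31 diol
Product: 32 (1R,2S,5E,7E,11R,12S)-11-hydroxy-1,5,11-trimethyl-8-(propan-2-yl)-15-oxabicyclo[10.2.1]pentadeca-5,7-dien-2-yl acetate
Conditions: Ac2O, pyridine, DMAP (cat.), CH2Cl2, rt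
Reagents that add atoms: acetic anhydride, CC(=O)OC(C)=O
Why: DMAP-catalysed acylation takes place at the secondary C1 hydroxyl; the tertiary C10 hydroxyl does not react under these conditions.

## Compound list

1 | (R)-linalool, (3R)-3,7-dimethylocta-1,6-dien-3-ol | CC(C)=CCC[C@@](C)(O)C=C | starting material
2 | (2E,6R)-2,6-dimethylocta-2,7-diene-1,6-diol | OC/C(C)=C/CC[C@@](C)(O)C=C | intermediate
3 | [(2R,3R)-3-[(3R)-3-hydroxy-3-methylpent-4-en-1-yl]-2-methyloxiran-2-yl]methanol | OC[C@@]1(C)O[C@@H]1CC[C@@](C)(O)C=C | intermediate (not isolated)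
4 | (2R)-2-[(2S,5R)-5-ethenyl-5-methyloxolan-2-yl]propane-1,2-diol | OC[C@@](C)(O)[C@@H]1CC[C@](C)(C=C)O1 | intermediate
5 | (4R)-4-[(2S,5R)-5-ethenyl-5-methyloxolan-2-yl]-2,2,4-trimethyl-1,3-dioxolane | CC1(C)OC[C@@](C)(O1)[C@@H]2CC[C@](C)(C=C)O2 | intermediate
6 | secondary ozonide of 5, (4R)-2,2,4-trimethyl-4-[(2S,5R)-5-methyl-5-(1,2,4-trioxolan-3-yl)oxolan-2-yl]-1,3-dioxolane (both configurations at the trioxolane carbon) | CC1(C)OC[C@@](C)(O1)[C@@H]2CC[C@](C)(C3OCOO3)O2 | intermediate (not isolated)
7 | (2R,5S)-2-methyl-5-[(4R)-2,2,4-trimethyl-1,3-dioxolan-4-yl]oxolane-2-carbaldehyde | CC1(C)OC[C@@](C)(O1)[C@@H]2CC[C@](C)(C=O)O2 | intermediate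
8 | propargyl alcohol, prop-2-yn-1-ol | C#CCO | starting material
9 | 4-(propan-2-yl)-2,5-dihydro-1,2-oxamagnesole (chelated alkenylmagnesium alkoxide) | CC(C)C1=C[Mg]OC1 | intermediate (not isolated)
10 | (2Z)-3-iodo-2-(propan-2-yl)prop-2-en-1-ol | I/C=C(/C(C)C)CO | intermediate
11 | tert-butyl{[(2Z)-3-iodo-2-(propan-2-yl)prop-2-en-1-yl]oxy}diphenylsilane | I/C=C(/C(C)C)CO[Si](c1ccccc1)(c1ccccc1)C(C)(C)C | intermediate
12 | but-3-yn-1-ol | C#CCCO | starting material
13 | dimethyl[(1E)-4-(dimethylalumanyloxy)-2-methylbut-1-en-1-yl]alumane | C[Al](C)/C=C(\C)CCO[Al](C)C | intermediate (not isolated)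
14 | (3E,5Z)-6-({[tert-butyl(diphenyl)silyl]oxy}methyl)-3,7-dimethylocta-3,5-dien-1-ol | OCC/C(C)=C/C=C(/C(C)C)CO[Si](c1ccccc1)(c1ccccc1)C(C)(C)C | intermediate
15 | tert-butyl{[(2Z,4E)-7-iodo-5-methyl-2-(propan-2-yl)hepta-2,4-dien-1-yl]oxy}diphenylsilane | ICC/C(C)=C/C=C(/C(C)C)CO[Si](c1ccccc1)(c1ccccc1)C(C)(C)C | intermediate
16 | [(3E,5Z)-6-({[tert-butyl(diphenyl)silyl]oxy}methyl)-3,7-dimethylocta-3,5-dien-1-yl]lithium | [Li]CC/C(C)=C/C=C(/C(C)C)CO[Si](c1ccccc1)(c1ccccc1)C(C)(C)C | intermediate (not isolated)
17 | (4E,6Z)-7-({[tert-butyl(diphenyl)silyl]oxy}methyl)-4,8-dimethyl-1-[(2R,5S)-2-methyl-5-[(4R)-2,2,4-trimethyl-1,3-dioxolan-4-yl]oxolan-2-yl]nona-4,6-dien-1-ol, both C1 epimers | CC1(C)OC[C@@](C)(O1)[C@@H]2CC[C@@](C)(O2)C(O)CC/C(C)=C/C=C(/C(C)C)CO[Si](c3ccccc3)(c3ccccc3)C(C)(C)C | intermediate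
18 | (4E,6Z)-7-({[tert-butyl(diphenyl)silyl]oxy}methyl)-4,8-dimethyl-1-[(2R,5S)-2-methyl-5-[(4R)-2,2,4-trimethyl-1,3-dioxolan-4-yl]oxolan-2-yl]nona-4,6-dien-1-one | CC1(C)OC[C@@](C)(O1)[C@@H]2CC[C@@](C)(O2)C(=O)CC/C(C)=C/C=C(/C(C)C)CO[Si](c3ccccc3)(c3ccccc3)C(C)(C)C | intermediate
19 | (1S,4E,6Z)-7-({[tert-butyl(diphenyl)silyl]oxy}methyl)-4,8-dimethyl-1-[(2R,5S)-2-methyl-5-[(4R)-2,2,4-trimethyl-1,3-dioxolan-4-yl]oxolan-2-yl]nona-4,6-dien-1-ol | CC1(C)OC[C@@](C)(O1)[C@@H]2CC[C@@](C)(O2)[C@@H](O)CC/C(C)=C/C=C(/C(C)C)CO[Si](c3ccccc3)(c3ccccc3)C(C)(C)C | intermediate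
20 | C1 tert-butyldimethylsilyl ether of 19 | CC1(C)OC[C@@](C)(O1)[C@@H]2CC[C@@](C)(O2)[C@@H](O[Si](C)(C)C(C)(C)C)CC/C(C)=C/C=C(/C(C)C)CO[Si](c3ccccc3)(c3ccccc3)C(C)(C)C | intermediate
21 | (2R)-2-[(2S,5R)-5-[(1S,4E,6Z)-1-{[tert-butyl(dimethyl)silyl]oxy}-7-({[tert-butyl(diphenyl)silyl]oxy}methyl)-4,8-dimethylnona-4,6-dien-1-yl]-5-methyloxolan-2-yl]propane-1,2-diol | OC[C@@](C)(O)[C@@H]1CC[C@@](C)(O1)[C@@H](O[Si](C)(C)C(C)(C)C)CC/C(C)=C/C=C(/C(C)C)CO[Si](c2ccccc2)(c2ccccc2)C(C)(C)C | intermediate (not isolated)
22 | 1-[(2S,5R)-5-[(1S,4E,6Z)-1-{[tert-butyl(dimethyl)silyl]oxy}-7-({[tert-butyl(diphenyl)silyl]oxy}methyl)-4,8-dimethylnona-4,6-dien-1-yl]-5-methyloxolan-2-yl]ethan-1-one | CC(=O)[C@@H]1CC[C@@](C)(O1)[C@@H](O[Si](C)(C)C(C)(C)C)CC/C(C)=C/C=C(/C(C)C)CO[Si](c2ccccc2)(c2ccccc2)C(C)(C)C | intermediate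
23 | lithium enolate of 22 (enolate toward the methyl carbon, the future C9) | [Li]OC(=C)[C@@H]1CC[C@@](C)(O1)[C@@H](O[Si](C)(C)C(C)(C)C)CC/C(C)=C/C=C(/C(C)C)CO[Si](c2ccccc2)(c2ccccc2)C(C)(C)C | intermediate (not isolated)
24 | 2-(phenylsulfanyl) derivative of 22 | O=C(CSc1ccccc1)[C@@H]2CC[C@@](C)(O2)[C@@H](O[Si](C)(C)C(C)(C)C)CC/C(C)=C/C=C(/C(C)C)CO[Si](c3ccccc3)(c3ccccc3)C(C)(C)C | intermediate
25 | 2-(benzenesulfonyl) derivative of 22 | O=C(CS(=O)(=O)c1ccccc1)[C@@H]2CC[C@@](C)(O2)[C@@H](O[Si](C)(C)C(C)(C)C)CC/C(C)=C/C=C(/C(C)C)CO[Si](c3ccccc3)(c3ccccc3)C(C)(C)C | intermediate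
26 | 2-(benzenesulfonyl)-1-[(2S,5R)-5-[(1S,4E,6Z)-1-{[tert-butyl(dimethyl)silyl]oxy}-7-(hydroxymethyl)-4,8-dimethylnona-4,6-dien-1-yl]-5-methyloxolan-2-yl]ethan-1-one | O=C(CS(=O)(=O)c1ccccc1)[C@@H]2CC[C@@](C)(O2)[C@@H](O[Si](C)(C)C(C)(C)C)CC/C(C)=C/C=C(/C(C)C)CO | intermediate
27 | 2-(benzenesulfonyl)-1-[(2S,5R)-5-[(1S,4E,6Z)-7-(bromomethyl)-1-{[tert-butyl(dimethyl)silyl]oxy}-4,8-dimethylnona-4,6-dien-1-yl]-5-methyloxolan-2-yl]ethan-1-one | O=C(CS(=O)(=O)c1ccccc1)[C@@H]1CC[C@@](C)(O1)[C@@H](O[Si](C)(C)C(C)(C)C)CC/C(C)=C/C=C(/C(C)C)CBr | intermediate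
28 | (1S,5E,7E,11S,12R)-3-(benzenesulfonyl)-11-{[tert-butyl(dimethyl)silyl]oxy}-8,12-dimethyl-5-(propan-2-yl)-15-oxabicyclo[10.2.1]pentadeca-5,7-dien-2-one, both C3 epimers | CC(C)(C)[Si](C)(C)O[C@H]1CC/C(C)=C/C=C(/C(C)C)CC(S(=O)(=O)c3ccccc3)C(=O)[C@@H]2CC[C@@]1(C)O2 | intermediate
29 | (1S,5E,7E,11S,12R)-11-{[tert-butyl(dimethyl)silyl]oxy}-8,12-dimethyl-5-(propan-2-yl)-15-oxabicyclo[10.2.1]pentadeca-5,7-dien-2-one | CC(C)(C)[Si](C)(C)O[C@H]1CC/C(C)=C/C=C(/C(C)C)CCC(=O)[C@@H]2CC[C@@]1(C)O2 | intermediate
30 | (1S,2R,5E,7E,11S,12R)-11-{[tert-butyl(dimethyl)silyl]oxy}-2,8,12-trimethyl-5-(propan-2-yl)-15-oxabicyclo[10.2.1]pentadeca-5,7-dien-2-ol | CC(C)(C)[Si](C)(C)O[C@H]1CC/C(C)=C/C=C(/C(C)C)CC[C@@](C)(O)[C@@H]2CC[C@@]1(C)O2 | intermediate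
31 | (1R,2S,5E,7E,11R,12S)-1,5,11-trimethyl-8-(propan-2-yl)-15-oxabicyclo[10.2.1]pentadeca-5,7-diene-2,11-diol | O[C@H]1CC/C(C)=C/C=C(/C(C)C)CC[C@@](C)(O)[C@@H]2CC[C@@]1(C)O2 | intermediate
32 | (1R,2S,5E,7E,11R,12S)-11-hydroxy-1,5,11-trimethyl-8-(propan-2-yl)-15-oxabicyclo[10.2.1]pentadeca-5,7-dien-2-yl acetate | CC(=O)O[C@H]1CC/C(C)=C/C=C(/C(C)C)CC[C@@](C)(O)[C@@H]2CC[C@@]1(C)O2 | target

## Step count and least certain steps

Total step count: 22 steps. Longest linear sequence: 18 steps (steps 1–4 and 9–22 from 1; the branch from 8 through steps 5–8 and 9–22 is equally long).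

**Step 18 (key step).** Ring closure may lose to intermolecular alkylation, giving oligomers. The ambident carbanion may alkylate on oxygen. The dienylic bromide may ionise or be attacked at C6, giving a smaller ring or a scrambled C6=C7 geometry. Fallback: the same C8–C9 bond is closed by a Tsuji–Trost allylic alkylation. It sets out from alcohol 26, which methyl chloroformate and pyridine convert into the allylic methyl carbonate F1. Pd(PPh3)4 in THF under slow addition ionises F1 to a dienyl palladium complex, which the keto sulfone, deprotonated by the methoxide released, attacks at the less hindered terminus C8. The route is rejoined at 28. The price is that a π-allyl intermediate may equilibrate the C6=C7 geometry, which the direct displacement avoids.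

**Step 11.** Hydride transfer to the ketone next to the fully substituted C14 may be slow, so that uncatalysed reduction erodes the facial selectivity, or the borane may add to the diene. Fallback: C1 is set during C–C bond formation instead. Starting from iodide 15, iodine–zinc exchange with Et2Zn (CuI cat.) gives the diorganozinc F2. F2 is added to aldehyde 7 in the presence of Ti(OiPr)4 and (1R,2R)-N,N′-bis(trifluoromethanesulfonyl)cyclohexane-1,2-diamine. The established sense of this catalyst corresponds to the 1S carbinol, and the route is rejoined at 19 with steps 9 and 10 omitted. Only one of the two alkyl groups on zinc is transferred, which costs chain material.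

**Step 17.** The acidic C9 methylene may be brominated, the keto sulfone may alkylate prematurely between molecules, or the dienylic bromide may ionise during isolation with allylic transposition. Fallback: from 26, MsCl, LiCl and 2,4,6-collidine in DMF give the less labile allylic chloride F3. F3 is cyclised with Cs2CO3 in the presence of CsI, so that halide exchange and ring closure occur in one flask, and the route is rejoined at 28.

**Step 19.** Excess SmI2 may reduce the product, an α-alkoxy ketone, further and expel the oxolane oxygen from C11. Fallback: from 28, radical-chain desulfonylation with Bu3SnH and AIBN in toluene, which forms no ketyl at C10, returns to 29. No new compound is involved.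

**Step 20.** The Grignard reagent may enolise the ketone toward C9 or C11 instead of adding, or facial selectivity may be incomplete if the ring keeps the carbonyl from lying syn to the oxolane oxygen.

**Step 14 (with step 15).** Proton exchange between product and enolate may lead to double sulfenylation and recovered ketone, and the later sulfide oxidation may touch the diene. Fallback: from 22, LiN(SiMe3)2 and Me3SiCl give the trimethylsilyl enol ether F4. NBS at −78 °C converts F4 into the bromo ketone F5, and PhSO2Na in DMF displaces bromide to give sulfone 25 directly. This bypasses 24 and any oxidant.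

## Further compounds

F1 | step 18 | allylic methyl carbonate of 26 (C8–OCO2Me) | O=C(CS(=O)(=O)c1ccccc1)[C@@H]2CC[C@@](C)(O2)[C@@H](O[Si](C)(C)C(C)(C)C)CC/C(C)=C/C=C(/C(C)C)COC(=O)OC
F2 | step 11 | bis[(3E,5Z)-6-({[tert-butyl(diphenyl)silyl]oxy}methyl)-3,7-dimethylocta-3,5-dien-1-yl]zinc | [Zn](CC/C(C)=C/C=C(/C(C)C)CO[Si](c1ccccc1)(c1ccccc1)C(C)(C)C)CC/C(C)=C/C=C(/C(C)C)CO[Si](c2ccccc2)(c2ccccc2)C(C)(C)C
F3 | step 17 | allylic chloride analogue of 27 (C8–Cl) | O=C(CS(=O)(=O)c1ccccc1)[C@@H]2CC[C@@](C)(O2)[C@@H](O[Si](C)(C)C(C)(C)C)CC/C(C)=C/C=C(/C(C)C)CCl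
F0 | step 19 | none | none
F4 | step 14 | trimethylsilyl enol ether of 22 (C9=C10) | C=C(O[Si](C)(C)C)[C@@H]1CC[C@@](C)(O1)[C@@H](O[Si](C)(C)C(C)(C)C)CC/C(C)=C/C=C(/C(C)C)CO[Si](c2ccccc2)(c2ccccc2)C(C)(C)C
F5 | step 14 | C9 bromo ketone, 2-bromo analogue of 22 | O=C(CBr)[C@@H]1CC[C@@](C)(O1)[C@@H](O[Si](C)(C)C(C)(C)C)CC/C(C)=C/C=C(/C(C)C)CO[Si](c2ccccc2)(c2ccccc2)C(C)(C)C
A1 | alternative 1 | N-[(2Z,6Z)-2,6-dimethyl-9-(2-methyl-1,3-dioxolan-2-yl)nona-2,6-dienoyl]camphorsultam | CC1(C)[C@@H]2CC[C@]13CS(=O)(=O)N([C@@H]3C2)C(=O)/C(C)=C\CC/C(C)=C\CCC4(C)OCCO4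
A2 | alternative 1 | acyl sultam of the cis-oxolane diol spanning C9 to C4 | CC1(C)[C@@H]2CC[C@]13CS(=O)(=O)N([C@@H]3C2)C(=O)[C@@](C)(O)[C@@H]1CC[C@@](C)(O1)[C@@H](O)CCC4(C)OCCO4
A3 | alternative 2 | acyclic diyne with methyl-capped alkynes at C12 and C13, C10/C11 acetonide, C14 triethylsilyl ether and C1 acetate | CC#C[C@@](C)(O[Si](CC)(CC)CC)[C@@H](OC(C)=O)CC/C(C)=C/C=C(/C(C)C)CC[C@@]1(C)OC(C)(C)O[C@@H]1C#CC
A4 | alternative 2 | 14-membered cycloalkyne with C12≡C13, C10/C11 acetonide and C14 triethylsilyl ether | CC(=O)O[C@H]1CC/C(C)=C/C=C(/C(C)C)CC[C@@]2(C)OC(C)(C)O[C@@H]2C#C[C@@]1(C)O[Si](CC)(CC)CC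
A5 | alternative 3 | 6-acetoxy-6-methyl-2H-pyran-3(6H)-one (racemic) | CC(=O)OC1(C)C=CC(=O)CO1
A6 | alternative 3 | 1,1-dimethoxyethene | C=C(OC)OC
A7 | alternative 3 | 7,7-dimethoxy-5-methyl-8-oxabicyclo[3.2.1]oct-3-en-2-one | O=C1C=C[C@@]2(C)CC(OC)(OC)[C@@H]1O2
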